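I started from a one-step world, in which substrate turns straight into target and heat merely hurries it. These flasks are not that world, because target itself goes on to over-reaction product.

| setting | green | violet | grey | blue |
|---|---|---|---|---|
| substrate | 0.20 mM | 0.20 mM | 0.20 mM | 0.20 mM |
| partner | 0.240 mM | 0.240 mM | 0.240 mM | 0.240 mM |
| protic impurity | 0.0200 mM | 0.0200 mM | 0.0200 mM | 0.0200 mM |
| temperature | 60 °C | 85 °C | 35 °C | 10 °C |
| time | 50 s | 50 s | 50 s | 50 s |

- the flask that comes out highest in amount of target, in percent of the substrate charged, or "all alike" when all lie within 1.5 percentage points (green / violet / grey / blue / all alike)
- target at the end, in percent of the substrate charged, green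
- target at the end, in percent of the substrate charged, violet
- target at the end, in percent of the substrate charged, grey
- target at the end, in percent of the substrate charged, blue

- all constants are for 60 °C and move with temperature by the activation energies

    intermediate → decomposed reagent (k1 = 0.084 s⁻¹, Ea1 = 79.0 kJ mol⁻¹)
    intermediate → target (k2 = 1.4 s⁻¹, Ea2 = 81.0 kJ mol⁻¹)
    partner + protic impurity → quenched reagent (k3 = 46000 M⁻¹ s⁻¹, Ea3 = 30.0 kJ mol⁻¹)
    target → over-reaction product (k4 = 0.067 s⁻¹, Ea4 = 82.0 kJ mol⁻¹)
    substrate + partner → intermediate + by-product (k5 = 1600 M⁻¹ s⁻¹, Ea5 = 42.0 kJ mol⁻¹)
    (constants at 60 °C)

I went through grey in slow motion. In the first instants partner meets two things: protic impurity, which quenches it, and substrate, with which it couples to intermediate and by-product. At 60 °C the quenching constant 46000 M⁻¹ s⁻¹ is 28.8 times the coupling constant 1600 M⁻¹ s⁻¹, so I took the 0.0200 mM of impurity off the partner at once. That left 0.220 mM of partner against 0.20 mM of substrate. Coupling takes one of each, so their difference stayed frozen at 0.0200 mM, which is small.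

In the middle I therefore treated the two as equal, which gives a slowing tail: the share unconverted is one over one plus the time divided by a coupling time, here 10.7 s in grey. After 50 s that meant 82.4% converted. Intermediate splits between target and decomposed reagent at 1.4 s⁻¹ against 0.084 s⁻¹, and the activation energies of these steps, 81.0 kJ mol⁻¹ and 79.0 kJ mol⁻¹, lie close together, so I froze the selectivity, the share going to target, at 94.3%.

Last, target goes on to over-reaction product by a first-order step, whose half-life at a given temperature is the same however much target stands. In grey it gives 114 s, and this number, the time in which over-reaction halves whatever target stands at that temperature, target's half-life, is the one I carried. The same sum gave 10.3 s in green and 1.31 s in violet, both shorter than the time, so I expected little target in those two. In blue the half-life of intermediate going to target is 86.6 s, longer than the time, so I expected material still waiting there as intermediate. For grey I could only bracket the answer: 77.7% if target were freshly made at the reading, and 57.3% if it had aged the whole time. I committed to grey as the best flask, somewhere between those two figures.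

The forecast also named grey, with green 6.5%, violet 0.02%, grey 65% and blue 12%, and its ground was “The outcome is therefore set by timing”.

The simulation gave grey, with green 6.45%, violet 0.0186%, grey 64.8% and blue 12.0%.

Over-reaction is what stripped violet: with that step taken away, violet's target at the end stood at 94.5% instead of 0.0186%, and the half-life there, 1.31 s, is short against 50 s. The carried 114 s reaches further in grey. At 50 s grey held 81.0% as target, substrate and intermediate together, and halving that for the remaining 450 s gave me 5.28%. Grey left until 500 s stood at 5.85%.

All constants belong to no real substance, and the outcome is calculated.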